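**Plan**

- Cuts: the arene is traced back to a cyclohexane-1,3-dione. Its ring bonds C(alkyl-bearing)–CH(CO2Me) and CH2–C(=O) are cut to an (R)-δ-alkoxy enone plus dimethyl malonate. The enone is cut at its C=C (to methyl vinyl ketone) and at the carbinol–allyl bond (to a C12 aldehyde).
- Forward order: monobenzylated 1,12-dodecanediol → aldehyde → (R)-homoallylic PMB ether → enone → the single ring by Michael–Claisen annulation → decarboxylation → methyl enol ether → PMB-for-acetyl exchange → dehydrogenation to the arene → debenzylation.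
- Enabling feature: the benzene ring with OMe and OH on the two carbons meta to the alkyl-bearing carbon is the dehydrogenated form of a symmetric 5-alkylcyclohexane-1,3-dione. One O-methylation therefore tells the two oxygens apart without desymmetrising a resorcinol.
- Stereochemistry: the only stereocentre (side-chain C-2, R) is set by reagent-controlled allylboration of the aldehyde. Afterwards it is never α to a carbonyl and its C–O bond is never broken.

Key step: step 6

Remark: 12–14 are written as keto tautomers although they are largely enolised; the ring or chain stereocentres created in 11–13 and 15–18 are uncontrolled and vanish on aromatisation; the primary alcohol travels as a benzyl ether because it must outlast methoxide, hydroxide, acid, DDQ and silyl triflate and can leave last by hydrogenolysis.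

**Route**

Step 1
Reactants: 1 1,12-dodecanediol
Product: 2 12-(benzyloxy)dodecan-1-ol
Conditions: 1 (3 equiv), NaH (1 equiv), BnBr (1 equiv), n-Bu4NI (cat.), THF/DMF, 0 °C to rt; excess 1 recovered
Reagents that add atoms: benzyl bromide, BrCc1ccccc1
Why: Williamson etherification of the mono-alkoxide, where the excess of diol should make the mono-ether the main product.

Step 2
Reactants: 2 12-(benzyloxy)dodecan-1-ol
Product: 3 12-(benzyloxy)dodecanal
Conditions: TEMPO (10 mol %), PhI(OAc)2 (1.1 equiv), CH2Cl2, rt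
Reagents that add atoms: none
Why: TEMPO/PhI(OAc)2 (oxoammonium) oxidation takes a primary alcohol to the aldehyde without over-oxidation and leaves the benzyl ether alone.

Step 3
Reactants: 3 12-(benzyloxy)dodecanal; 4 allylmagnesium bromide
Product: 6 (4R)-15-(benzyloxy)pentadec-1-en-4-ol, via diisopinocampheylborinate 5 (not isolated)
Conditions: (−)-Ipc2BOMe (from (+)-α-pinene) and 4, Et2O, −78 °C to rt; then 3, −78 °C; then 3 M NaOH, 30% H2O2, rt
Reagents that add atoms: none
Why: Brown asymmetric allylboration through a chair Zimmerman–Traxler transition state, in which the isopinocampheyl groups derived from (+)-α-pinene steer the allyl group to the si face of the aldehyde and so set the (R)-carbinol, the only stereocentre of the target.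

Step 4
Reactants: 6 (4R)-15-(benzyloxy)pentadec-1-en-4-ol
Product: 7 1-({[(4R)-15-(benzyloxy)pentadec-1-en-4-yl]oxy}methyl)-4-methoxybenzene
Conditions: NaH, 4-methoxybenzyl chloride, n-Bu4NI (cat.), DMF, 0 °C to rt
Reagents that add atoms: 4-methoxybenzyl chloride, COc1ccc(CCl)cc1
Why: Williamson etherification of the secondary alkoxide with an activated benzylic halide, in which the C–O bond of the stereocentre is not broken.

Step 5
Reactants: 7 1-({[(4R)-15-(benzyloxy)pentadec-1-en-4-yl]oxy}methyl)-4-methoxybenzene; 8 methyl vinyl ketone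
Product: 9 (3E,6R)-17-(benzyloxy)-6-[(4-methoxybenzyl)oxy]heptadec-3-en-2-one
Conditions: second-generation Hoveyda–Grubbs catalyst, RuCl2(H2IMes)(=CH-C6H4-2-OiPr) (3 mol %), 8 (4 equiv), CH2Cl2, 40 °C
Reagents that add atoms: none
Why: olefin cross-metathesis of a terminal alkene with an electron-poor enone partner that does not homodimerise, which should give the conjugated E-enone under thermodynamic control.

Step 6
Reactants: 9 (3E,6R)-17-(benzyloxy)-6-[(4-methoxybenzyl)oxy]heptadec-3-en-2-one; 10 dimethyl malonate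
Product: 12 methyl 6-{(2R)-13-(benzyloxy)-2-[(4-methoxybenzyl)oxy]tridecyl}-2,4-dioxocyclohexane-1-carboxylate, via malonate Michael adduct 11 (not isolated)
Conditions: 10 (1.3 equiv), NaOMe (1.2 equiv), MeOH, 0 °C to rt, then 65 °C; cold 1 M HCl to pH 3
Reagents that add atoms: none
Why: Sodium dimethyl malonate, a soft stabilised carbanion, adds 1,4 to the β-carbon of enone 9 to give 11, whose methyl-ketone enolate then attacks one malonate ester carbonyl and expels methoxide, so that the Cβ–CH(CO2Me) and CH2–C(=O) ring bonds form in one flask. The closest known reaction type is the Michael–Claisen (Dieckmann-type) annulation of alk-3-en-2-ones with malonates that delivers 5-alkylcyclohexane-1,3-diones. The six-membered carbocycle closes in a 6-exo-trig mode (enolate carbon onto the ester C=O, which stays outside the ring), and irreversible deprotonation of the resulting β-diketone pulls the sequence forward. The two new ring stereocentres (C-1 and C-6) are not controlled and need not be, since C-1 is lost on decarboxylation and C-6 ends as an sp2 arene carbon, while the side-chain carbinol has no acidic hydrogen and stays R. The step needs 1,4- over 1,2-addition and no E1cB loss of the δ-alkoxy group through the γ-dienolate; this is secured by the soft malonate anion kept in slight excess over NaOMe, by running the Michael addition cold before heating, and by the poor leaving ability of 4-methoxybenzyl oxide.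

Step 7
Reactants: 12 methyl 6-{(2R)-13-(benzyloxy)-2-[(4-methoxybenzyl)oxy]tridecyl}-2,4-dioxocyclohexane-1-carboxylate
Product: 14 5-{(2R)-13-(benzyloxy)-2-[(4-methoxybenzyl)oxy]tridecyl}cyclohexane-1,3-dione, via dioxocyclohexanecarboxylic acid 13 (not isolated)
Conditions: 2 M NaOH, MeOH/H2O, 70 °C; 1 M HCl to pH 3 at 0 °C; extract into toluene, 80 °C
Reagents that add atoms: none
Why: saponification of the β-keto ester followed by thermal decarboxylation of the β-keto acid through its cyclic six-membered transition state, with cold acidification and heating only in toluene so that the PMB ether survives and a dione results whose substituted ring carbon is no longer stereogenic.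

Step 8
Reactants: 14 5-{(2R)-13-(benzyloxy)-2-[(4-methoxybenzyl)oxy]tridecyl}cyclohexane-1,3-dione
Product: 15 5-{(2R)-13-(benzyloxy)-2-[(4-methoxybenzyl)oxy]tridecyl}-3-methoxycyclohex-2-en-1-one (C-5 epimers)
Conditions: MeOH, HC(OMe)3 (3 equiv), TsOH·H2O (5 mol %), rt; Et3N quench
Reagents that add atoms: methanol, CO
Why: acid-catalysed vinylogous esterification (enol ether formation) of a cyclic 1,3-dione, which can give only one constitutional methyl enol ether because 14 is symmetric and thereby fixes which oxygen becomes OMe and which OH.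

Step 9
Reactants: 15 5-{(2R)-13-(benzyloxy)-2-[(4-methoxybenzyl)oxy]tridecyl}-3-methoxycyclohex-2-en-1-one
Product: 16 5-[(2R)-13-(benzyloxy)-2-hydroxytridecyl]-3-methoxycyclohex-2-en-1-one
Conditions: DDQ (1.3 equiv), CH2Cl2/pH 7 phosphate buffer (10:1), 0 °C
Reagents that add atoms: none
Why: oxidative cleavage of the PMB ether by DDQ (hydride abstraction to the anisyl oxocarbenium ion, then hydrolysis), which is much faster than attack on the plain benzyl ether and is placed before any electron-rich phenol exists.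

Step 10
Reactants: 16 5-[(2R)-13-(benzyloxy)-2-hydroxytridecyl]-3-methoxycyclohex-2-en-1-one
Product: 17 (2R)-13-(benzyloxy)-1-(3-methoxy-5-oxocyclohex-3-en-1-yl)tridecan-2-yl acetate
Conditions: Ac2O, pyridine, DMAP (cat.), CH2Cl2, 0 °C to rt
Reagents that add atoms: acetic anhydride, CC(=O)OC(C)=O
Why: DMAP-catalysed O-acylation of the secondary alcohol, with retention because only the O–H bond reacts.

Step 11
Reactants: 17 (2R)-13-(benzyloxy)-1-(3-methoxy-5-oxocyclohex-3-en-1-yl)tridecan-2-yl acetate
Product: 20 (2R)-13-(benzyloxy)-1-(3-hydroxy-5-methoxyphenyl)tridecan-2-yl acetate, via trimethylsilyl dienol ether 18 (not isolated), via cross-conjugated cyclohexadienone 19 (not isolated)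
Conditions: TMSOTf (1.3 equiv), Et3N (2 equiv), CH2Cl2, 0 °C; evaporate, pentane, filter; Pd(OAc)2 (1.1 equiv), MeCN, rt
Reagents that add atoms: none
Why: soft enolisation of the vinylogous ester (O-silylation, then amine deprotonation at C-6, the way 1-methoxy-3-silyloxy-1,3-dienes are made from β-methoxy enones) followed by Saegusa–Ito dehydrosilylation, whose dienone tautomerises at once to the phenol, while the acetate is not enolised by Et3N/TMSOTf at 0 °C.

Step 12
Reactants: 20 (2R)-13-(benzyloxy)-1-(3-hydroxy-5-methoxyphenyl)tridecan-2-yl acetate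
Product: 21 (2R)-13-hydroxy-1-(3-hydroxy-5-methoxyphenyl)tridecan-2-yl acetate
Conditions: H2 (1 atm), 10% Pd/C, EtOAc/EtOH, rt
Reagents that add atoms: none
Why: hydrogenolysis of the primary benzyl ether over palladium, which leaves the secondary acetate, the phenol, the aryl methyl ether and the non-benzylic C-2 stereocentre untouched.

**Compound list**

1 | 1,12-dodecanediol | OCCCCCCCCCCCCO | starting material
2 | 12-(benzyloxy)dodecan-1-ol | OCCCCCCCCCCCCOCc1ccccc1 | intermediate
3 | 12-(benzyloxy)dodecanal | O=CCCCCCCCCCCCOCc1ccccc1 | intermediate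
4 | allylmagnesium bromide | C=CC[Mg]Br | starting material
5 | (4R)-15-(benzyloxy)pentadec-1-en-4-yl diisopinocampheylborinate | C=CC[C@@H](CCCCCCCCCCCOCc1ccccc1)OB([C@@H]1C[C@@H]2C[C@H]([C@H]1C)C2(C)C)[C@@H]1C[C@@H]2C[C@H]([C@H]1C)C2(C)C | intermediate (not isolated)
6 | (4R)-15-(benzyloxy)pentadec-1-en-4-ol | C=CC[C@@H](CCCCCCCCCCCOCc1ccccc1)O | intermediate
7 | 1-({[(4R)-15-(benzyloxy)pentadec-1-en-4-yl]oxy}methyl)-4-methoxybenzene | C=CC[C@@H](CCCCCCCCCCCOCc1ccccc1)OCc1ccc(OC)cc1 | intermediate
8 | methyl vinyl ketone (but-3-en-2-one) | CC(=O)C=C | starting material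
9 | (3E,6R)-17-(benzyloxy)-6-[(4-methoxybenzyl)oxy]heptadec-3-en-2-one | CC(=O)/C=C/C[C@@H](CCCCCCCCCCCOCc1ccccc1)OCc1ccc(OC)cc1 | intermediate
10 | dimethyl malonate | COC(=O)CC(=O)OC | starting material
11 | dimethyl 2-{(6R)-17-(benzyloxy)-6-[(4-methoxybenzyl)oxy]-2-oxoheptadecan-4-yl}malonate (C-4 epimers) | COC(=O)C(C(=O)OC)C(CC(C)=O)C[C@@H](CCCCCCCCCCCOCc1ccccc1)OCc1ccc(OC)cc1 | intermediate (not isolated)
12 | methyl 6-{(2R)-13-(benzyloxy)-2-[(4-methoxybenzyl)oxy]tridecyl}-2,4-dioxocyclohexane-1-carboxylate (ring epimers) | COC(=O)C1C(=O)CC(=O)CC1C[C@@H](CCCCCCCCCCCOCc1ccccc1)OCc1ccc(OC)cc1 | intermediate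
13 | 6-{(2R)-13-(benzyloxy)-2-[(4-methoxybenzyl)oxy]tridecyl}-2,4-dioxocyclohexane-1-carboxylic acid | OC(=O)C1C(=O)CC(=O)CC1C[C@@H](CCCCCCCCCCCOCc1ccccc1)OCc1ccc(OC)cc1 | intermediate (not isolated)
14 | 5-{(2R)-13-(benzyloxy)-2-[(4-methoxybenzyl)oxy]tridecyl}cyclohexane-1,3-dione | O=C1CC(=O)CC(C[C@@H](CCCCCCCCCCCOCc2ccccc2)OCc2ccc(OC)cc2)C1 | intermediate
15 | 5-{(2R)-13-(benzyloxy)-2-[(4-methoxybenzyl)oxy]tridecyl}-3-methoxycyclohex-2-en-1-one (C-5 epimers) | COC1=CC(=O)CC(C[C@@H](CCCCCCCCCCCOCc2ccccc2)OCc2ccc(OC)cc2)C1 | intermediate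
16 | 5-[(2R)-13-(benzyloxy)-2-hydroxytridecyl]-3-methoxycyclohex-2-en-1-one | COC1=CC(=O)CC(C[C@@H](CCCCCCCCCCCOCc2ccccc2)O)C1 | intermediate
17 | (2R)-13-(benzyloxy)-1-(3-methoxy-5-oxocyclohex-3-en-1-yl)tridecan-2-yl acetate | COC1=CC(=O)CC(C[C@@H](CCCCCCCCCCCOCc2ccccc2)OC(C)=O)C1 | intermediate
18 | (2R)-13-(benzyloxy)-1-[5-methoxy-3-(trimethylsilyloxy)cyclohexa-2,4-dien-1-yl]tridecan-2-yl acetate | COC1=CC(O[Si](C)(C)C)=CC(C[C@@H](CCCCCCCCCCCOCc2ccccc2)OC(C)=O)C1 | intermediate (not isolated)
19 | (2R)-13-(benzyloxy)-1-(5-methoxy-3-oxocyclohexa-1,4-dien-1-yl)tridecan-2-yl acetate | COC1=CC(=O)C=C(C[C@@H](CCCCCCCCCCCOCc2ccccc2)OC(C)=O)C1 | intermediate (not isolated)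
20 | (2R)-13-(benzyloxy)-1-(3-hydroxy-5-methoxyphenyl)tridecan-2-yl acetate | COc1cc(O)cc(C[C@@H](CCCCCCCCCCCOCc2ccccc2)OC(C)=O)c1 | intermediate
21 | (2R)-13-hydroxy-1-(3-hydroxy-5-methoxyphenyl)tridecan-2-yl acetate | COc1cc(O)cc(C[C@@H](CCCCCCCCCCCO)OC(C)=O)c1 | target

**Count and risks**

Total steps: 12. Longest linear sequence: 12 steps (1 to 21).

Step 6 (annulation). Under methoxide at reflux the enone may be deprotonated at the γ-carbon and expel 4-methoxybenzyl oxide by an E1cB pathway, or the Michael adduct may revert instead of cyclising. The fallback sets out from 7 and reverses the roles of the two partners. Cross-metathesis of 7 with methyl acrylate over the same ruthenium catalyst should give methyl (2E,5R)-16-(benzyloxy)-5-[(4-methoxybenzyl)oxy]hexadec-2-enoate F1. Its γ-hydrogens are far less acidic than those of the enone, so the dienolate that leads to elimination is not formed. Sodium methyl acetoacetate (NaOMe, MeOH, reflux) then adds 1,4 to give dimethyl 2-acetyl-3-{(2R)-13-(benzyloxy)-2-[(4-methoxybenzyl)oxy]tridecyl}pentanedioate F2. In F2 the acetyl methyl enolate closes onto the CH2CO2Me ester in the same 6-exo-trig Claisen manner. After acidification this is 12, where the route is rejoined.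

Step 11 (aromatisation). The acetic acid released may protodesilylate 18 faster than it is palladated, or the ester may interfere with the soft enolisation, so that conversion stalls. The fallback sets out from 15 and aromatises before any ester is present, using the kinetic lithium enolate.
- LiN(iPr)2 (THF, −78 °C) and PhSeCl should give 5-{(2R)-13-(benzyloxy)-2-[(4-methoxybenzyl)oxy]tridecyl}-3-methoxy-6-(phenylselanyl)cyclohex-2-en-1-one F3.
- H2O2/pyridine in CH2Cl2 at 0 °C oxidises the selenide; syn-elimination and tautomerisation lead to 3-{(2R)-13-(benzyloxy)-2-[(4-methoxybenzyl)oxy]tridecyl}-5-methoxyphenol F4.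
- The phenol is masked with BnBr/K2CO3 in DMF as 1-(benzyloxy)-3-{(2R)-13-(benzyloxy)-2-[(4-methoxybenzyl)oxy]tridecyl}-5-methoxybenzene F5.
- DDQ in wet CH2Cl2 removes the PMB group to give (2R)-13-(benzyloxy)-1-[3-(benzyloxy)-5-methoxyphenyl]tridecan-2-ol F6.
- Ac2O/DMAP gives (2R)-13-(benzyloxy)-1-[3-(benzyloxy)-5-methoxyphenyl]tridecan-2-yl acetate F7.
- Hydrogenolysis of both benzyl ethers (H2, Pd/C) returns to the route at 21.

Step 3 (allylboration). Facial discrimination at the aldehyde may be incomplete, and since every intermediate is an oil the minor enantiomer could not be removed later. The fallback sets out from 3 and takes the stereocentre from a kinetic resolution instead.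
- Corey–Chaykovsky epoxidation (trimethylsulfonium iodide, NaH, DMSO/THF) should give racemic 2-[11-(benzyloxy)undecyl]oxirane F8.
- Hydrolytic kinetic resolution with (R,R)-(salen)Co(OAc) and 0.55 equiv of water is expected to leave (2R)-2-[11-(benzyloxy)undecyl]oxirane F9. The catalyst is the acetate of trivalent cobalt with the (R,R)-N,N′-bis(3,5-di-tert-butylsalicylidene)cyclohexane-1,2-diamine ligand. The unwanted half is converted to (2S)-13-(benzyloxy)tridecane-1,2-diol F10, which is separated.
- Opening of F9 at its terminal carbon with CH2=CHMgBr and catalytic CuI in THF at −30 °C keeps the configured C–O bond intact and gives 6, where the route is rejoined.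

**Further compounds**

F1 | step 6 | methyl (2E,5R)-16-(benzyloxy)-5-[(4-methoxybenzyl)oxy]hexadec-2-enoate | COC(=O)/C=C/C[C@@H](CCCCCCCCCCCOCc1ccccc1)OCc1ccc(OC)cc1
F2 | step 6 | dimethyl 2-acetyl-3-{(2R)-13-(benzyloxy)-2-[(4-methoxybenzyl)oxy]tridecyl}pentanedioate | COC(=O)CC(C[C@@H](CCCCCCCCCCCOCc1ccccc1)OCc1ccc(OC)cc1)C(C(C)=O)C(=O)OC
F3 | step 11 | 5-{(2R)-13-(benzyloxy)-2-[(4-methoxybenzyl)oxy]tridecyl}-3-methoxy-6-(phenylselanyl)cyclohex-2-en-1-one | COC1=CC(=O)C([Se]c2ccccc2)C(C[C@@H](CCCCCCCCCCCOCc2ccccc2)OCc2ccc(OC)cc2)C1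
F4 | step 11 | 3-{(2R)-13-(benzyloxy)-2-[(4-methoxybenzyl)oxy]tridecyl}-5-methoxyphenol | COc1cc(O)cc(C[C@@H](CCCCCCCCCCCOCc2ccccc2)OCc2ccc(OC)cc2)c1
F5 | step 11 | 1-(benzyloxy)-3-{(2R)-13-(benzyloxy)-2-[(4-methoxybenzyl)oxy]tridecyl}-5-methoxybenzene | COc1cc(OCc2ccccc2)cc(C[C@@H](CCCCCCCCCCCOCc2ccccc2)OCc2ccc(OC)cc2)c1
F6 | step 11 | (2R)-13-(benzyloxy)-1-[3-(benzyloxy)-5-methoxyphenyl]tridecan-2-ol | COc1cc(OCc2ccccc2)cc(C[C@@H](CCCCCCCCCCCOCc2ccccc2)O)c1
F7 | step 11 | (2R)-13-(benzyloxy)-1-[3-(benzyloxy)-5-methoxyphenyl]tridecan-2-yl acetate | COc1cc(OCc2ccccc2)cc(C[C@@H](CCCCCCCCCCCOCc2ccccc2)OC(C)=O)c1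
F8 | step 3 | racemic 2-[11-(benzyloxy)undecyl]oxirane | C1OC1CCCCCCCCCCCOCc1ccccc1
F9 | step 3 | (2R)-2-[11-(benzyloxy)undecyl]oxirane | C1O[C@@H]1CCCCCCCCCCCOCc1ccccc1
F10 | step 3 | (2S)-13-(benzyloxy)tridecane-1,2-diol | OC[C@@H](O)CCCCCCCCCCCOCc1ccccc1
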